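## Retrosynthetic overview

1. The feature used sits in the only ring, a 3,6-dihydro-2H-pyran (O1–C2–C3–C4=C5–C6). C2 carries O1 and the α-carbon of the α-methylene carboxyl group. This is the O–CH–C(=CH2)–CO2R array of a Morita–Baylis–Hillman (MBH) adduct, and its carbinol centre can be ionised and re-formed through the acrylate.
2. Acid ⇒ methyl ester ⇒ (cut O1–C2) a racemic open-chain MBH tert-butyl carbonate with a free C6 hydroxyl on a Z C4=C5 alkene. A chiral tertiary amine closes the ring by two successive SN2′ steps and sets C2. This is the only ring closure and the only stereocentre.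
3. Carbonate ⇒ (cut C2–Cα) an α-aluminoacrylate from methyl propiolate plus a Z β,γ-unsaturated aldehyde ⇒ (cut C3–C4) a Z vinyllithium plus ethylene oxide.
4. Z vinyl iodide ⇒ (cut C5–C1′) alkoxide-directed anti-carbomagnesiation of propargyl alcohol with homofarnesylmagnesium bromide, which fixes C3 and C6 cis.
5. Homofarnesyl bromide ⇒ (2E,6E)-farnesol by one-carbon homologation (oxidation, methylenation, hydroboration, bromination).

Key step: step 12

Atom labels: the ring numbers O1, C2, C3, C4, C5, C6 are used for the same atoms in all open-chain precursors. Cα is the acrylate carbon bonded to C2. "Homofarnesyl" is (3E,7E)-4,8,12-trimethyltrideca-3,7,11-trien-1-yl.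

The route is written for the catalyst pseudoenantiomer that steers the alkoxide to the Re face of C2, which gives (R). The sense of induction of this new closure cannot be derived from intermolecular cases, so the choice is fixed in a first screen.

## Route

Step 1
Reactants: 1 (2E,6E)-farnesol
Product: 2 (2E,6E)-farnesal
Conditions: TEMPO (10 mol %), PhI(OAc)2 (1.1 equiv), CH2Cl2, 0 °C → rt
Reagents that add atoms: none
Why: The oxoammonium (TEMPO/PhI(OAc)2) oxidation takes the primary allylic alcohol to the enal under nearly neutral conditions, so the 2E alkene should keep its geometry and the isolated trisubstituted alkenes stay untouched.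

Step 2
Reactants: 2 (2E,6E)-farnesal
Product: 3 (3E,7E)-4,8,12-trimethyltrideca-1,3,7,11-tetraene
Conditions: Ph3PCH3Br, n-BuLi, THF, 0 °C; then 2, −78 °C → rt
Reagents that add atoms: methyltriphenylphosphonium bromide, C[P+](c1ccccc1)(c1ccccc1)c1ccccc1.[Br-]
Why: Wittig methylenation with the non-stabilised ylide turns the enal carbonyl into a terminal vinyl group and leaves the E alkenes as they are.

Step 3
Reactants: 3 (3E,7E)-4,8,12-trimethyltrideca-1,3,7,11-tetraene
Product: 5 (3E,7E)-homofarnesol, via B-homofarnesyl-9-BBN 4 (not isolated)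
Conditions: 9-BBN (1.05 equiv), THF, 0 °C → rt; then 3 M NaOH, 30 % H2O2, 0 °C → rt
Reagents that add atoms: hydrogen peroxide, OO; 9-BBN, B1C2CCCC1CCC2 (its boron and ring are present only in 4)
Why: In this hydroboration–oxidation the bulky 9-BBN adds anti-Markovnikov only to the monosubstituted end of the 1,3-diene, because every other alkene is trisubstituted, and alkaline peroxide then replaces boron by hydroxyl.

Step 4
Reactants: 5 (3E,7E)-homofarnesol
Product: 6 (3E,7E)-homofarnesyl bromide
Conditions: CBr4, PPh3, CH2Cl2, 0 °C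
Reagents that add atoms: carbon tetrabromide, BrC(Br)(Br)Br
Why: The Appel reaction substitutes the primary, non-allylic hydroxyl by SN2 under neutral conditions that do not affect the polyene.

Step 5
Reactants: 6 (3E,7E)-homofarnesyl bromide; 7 propargyl alcohol
Product: 11 (2Z)-3-iodo-2-homofarnesylprop-2-en-1-ol, via homofarnesylmagnesium bromide 8 (not isolated), via bromomagnesium prop-2-yn-1-olate 9 (not isolated), via oxamagnesacyclopentene 10 (not isolated)
Conditions: (a) 6, Mg, THF, rt; (b) 7, MeMgBr (1.0 equiv), THF, −20 °C; (c) 8 (1.2 equiv) + 9, CuI (15 mol %), THF–Et2O, −10 °C → rt; (d) I2, THF, −30 → 0 °C; aq NH4Cl/Na2S2O3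
Reagents that add atoms: iodine, II; magnesium, [Mg], and methylmagnesium bromide, C[Mg]Br (the metal is present only in 8–10)
Why: The copper-catalysed, alkoxide-directed anti-carbomagnesiation of a propargylic alcohol places the alkyl group on C5 and magnesium on C4 inside a five-membered O–Mg chelate, so iodinolysis with retention should give the iodide with I cis to CH2OH (Z), while forming 9 with MeMgBr beforehand spares one equivalent of 8.

Step 6
Reactants: 11 (2Z)-3-iodo-2-homofarnesylprop-2-en-1-ol
Product: 12 tetrahydropyranyl (THP) ether of 11 (Z; mixture at the acetal carbon)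
Conditions: 3,4-dihydro-2H-pyran, PPTS (5 mol %), CH2Cl2, rt
Reagents that add atoms: 3,4-dihydro-2H-pyran, C1=COCCC1
Why: This is an acid-catalysed acetalisation, and an acetal is preferred to a silyl ether because a silyl group held cis to the C4 carbanion of step 7 could migrate from oxygen to carbon (retro-Brook 1,4-shift).

Step 7
Reactants: 12 THP ether of 11; 13 ethylene oxide
Product: 15 (3Z,7E,11E)-8,12,16-trimethyl-4-[(oxan-2-yloxy)methyl]heptadeca-3,7,11,15-tetraen-1-ol, via Z-vinyllithium 14 (not isolated)
Conditions: t-BuLi (2.05 equiv), Et2O, −78 °C; ethylene oxide (THF solution, 3 equiv), −78 → 0 °C; H2O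
Reagents that add atoms: ethylene oxide (13), C1CO1; tert-butyllithium, [Li]C(C)(C)C (lithium is present only in 14)
Why: Iodine–lithium exchange keeps the alkene geometry, and the vinyllithium, held by chelation to the acetal oxygen, opens ethylene oxide by SN2 and so adds C3 and C2 cis to C6.

Step 8
Reactants: 15 homoallylic alcohol
Product: 16 (3Z,7E,11E)-8,12,16-trimethyl-4-[(oxan-2-yloxy)methyl]heptadeca-3,7,11,15-tetraenal
Conditions: Dess–Martin periodinane, NaHCO3, CH2Cl2, 0 °C; short filtration, used at once
Reagents that add atoms: none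
Why: The bicarbonate-buffered Dess–Martin oxidation gives the aldehyde without amine base or strong acid, which is what keeps the C4=C5 alkene of this β,γ-unsaturated aldehyde from moving into conjugation.

Step 9
Reactants: 16 β,γ-unsaturated aldehyde; 17 methyl propiolate
Product: 19 methyl (5Z,9E,13E)-3-hydroxy-10,14,18-trimethyl-2-methylidene-6-[(oxan-2-yloxy)methyl]nonadeca-5,9,13,17-tetraenoate (racemic at C2), via α-aluminoacrylate 18 (not isolated)
Conditions: DIBAL-H (1.4 equiv), NMO (1.5 equiv), THF, 0 °C; 17 (1.5 equiv), 0 °C; then 16, 0 °C → rt; aq Rochelle salt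
Reagents that add atoms: methyl propiolate (17), C#CC(=O)OC; DIBAL-H, CC(C)C[AlH]CC(C)C (aluminium is present only in 18)
Why: Conjugate hydroalumination of the propiolate gives the non-basic vinylalane 18, which adds 1,2 to the enolisable aldehyde (vinylalumination) and so delivers the MBH-type alcohol without the amine of a true MBH reaction, and a racemate is acceptable because step 12 erases this centre.

Step 10
Reactants: 19 racemic MBH alcohol
Product: 20 methyl (5Z,9E,13E)-3-[(tert-butoxycarbonyl)oxy]-10,14,18-trimethyl-2-methylidene-6-[(oxan-2-yloxy)methyl]nonadeca-5,9,13,17-tetraenoate (racemic)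
Conditions: Boc2O (1.4 equiv), DMAP (10 mol %), CH2Cl2, 0 °C → rt
Reagents that add atoms: di-tert-butyl dicarbonate, CC(C)(C)OC(=O)OC(=O)OC(C)(C)C
Why: DMAP-catalysed O-acylation with Boc2O is the standard way to MBH carbonates, and the only free hydroxyl in 19 is the one at C2.

Step 11
Reactants: 20 THP-protected carbonate
Product: 21 methyl (5Z,9E,13E)-3-[(tert-butoxycarbonyl)oxy]-6-(hydroxymethyl)-10,14,18-trimethyl-2-methylidenenonadeca-5,9,13,17-tetraenoate (racemic; the cyclisation precursor)
Conditions: PPTS (20 mol %), MeOH, rt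
Reagents that add atoms: none
Why: Transacetalisation with a weak acid in methanol removes the THP group while the tert-butyl carbonate, the acrylate and the trisubstituted alkenes survive, and no base or fluoride is present that could start an uncatalysed, racemic ring closure.

Step 12
Reactants: 21 racemic MBH carbonate with free C6 hydroxyl
Product: 23 methyl 2-[(2R)-5-homofarnesyl-3,6-dihydro-2H-pyran-2-yl]prop-2-enoate, via allylic ammonium enoate 22 (not isolated)
Conditions: (DHQ)2PHAL or (DHQD)2PHAL (20 mol %, the pseudoenantiomer appropriate for (R)-23), 4 Å MS, toluene (0.02 M), rt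
Reagents that add atoms: (DHQ)2PHAL or (DHQD)2PHAL (catalyst; its atoms are present only in 22 and are released again), COc1ccc2nccc(C(C3CC4CCN3CC4CC)Oc3nnc(OC(C4CC5CCN4CC5CC)c4ccnc5ccc(OC)cc45)c4ccccc34)c2c1
Why: Proposed new method: a quinuclidine nitrogen of the catalyst adds to the acrylate CH2 of either enantiomer of 21 and expels tert-butyl carbonate (first SN2′), which loses CO2, so both enantiomers merge in the one ammonium enoate 22 with an sp2 C2, and the released tert-butoxide takes the proton of the C6 hydroxyl. The alkoxide then adds to C2 and expels the amine (second SN2′), which forms O1–C2, restores the exocyclic methylene and closes the dihydropyran in a 6-exo-trig mode, since the C2=Cα π bond that breaks lies outside the new ring. The closest known reaction type is the cinchona-amine-catalysed asymmetric allylic substitution of racemic, mostly aryl-substituted MBH carbonates by external oxygen nucleophiles (water, hydroperoxides, oximes, phenols), and what is new is the tethered aliphatic alcohol on an alkyl-substituted carbonate. The single new stereocentre C2 is controlled by the chiral ammonium group on the neighbouring CH2, which shields one face of the enoate so that the alkoxide should reach the Re face and give (R). The step needs attack at C2 rather than at CH2–N+, which the Z C4=C5 alkene secures by holding C3 and C6 cis (six-membered ring against a strained eight-membered one). It also needs closure to outrun loss of a doubly allylic C3 proton, capture by tert-butoxide and intermolecular etherification, which the tether, high dilution, dry conditions and a non-polar solvent favour.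

Step 13
Reactants: 23 methyl ester
Product: 24 2-[(2R)-5-homofarnesyl-3,6-dihydro-2H-pyran-2-yl]prop-2-enoic acid (target)
Conditions: LiOH·H2O (4 equiv), THF–MeOH–H2O, 0 °C → rt; then 1 M HCl to pH 3–4, 0 °C
Reagents that add atoms: lithium hydroxide, [Li+].[OH-]
Why: Saponification (BAc2) cleaves only the methyl ester, the ring alkoxide is too poor a leaving group and C2–H too weakly acidic for ring opening or epimerisation under these conditions, and the brief cold acidification spares the polyene.

## Compound list

1 | (2E,6E)-farnesol | CC(C)=CCC/C(C)=C/CC/C(C)=C/CO | starting material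
2 | (2E,6E)-farnesal | CC(C)=CCC/C(C)=C/CC/C(C)=C/C=O | intermediate
3 | (3E,7E)-4,8,12-trimethyltrideca-1,3,7,11-tetraene | CC(C)=CCC/C(C)=C/CC/C(C)=C/C=C | intermediate
4 | 9-homofarnesyl-9-borabicyclo[3.3.1]nonane (not isolated) | CC(C)=CCC/C(C)=C/CC/C(C)=C/CCB1C2CCCC1CCC2 | intermediate
5 | (3E,7E)-homofarnesol, (3E,7E)-4,8,12-trimethyltrideca-3,7,11-trien-1-ol | CC(C)=CCC/C(C)=C/CC/C(C)=C/CCO | intermediate
6 | (3E,7E)-homofarnesyl bromide | CC(C)=CCC/C(C)=C/CC/C(C)=C/CCBr | intermediate
7 | propargyl alcohol | C#CCO | starting material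
8 | homofarnesylmagnesium bromide (not isolated) | CC(C)=CCC/C(C)=C/CC/C(C)=C/CC[Mg]Br | intermediate
9 | bromomagnesium prop-2-yn-1-olate (not isolated) | C#CCO[Mg]Br | intermediate
10 | 4-homofarnesyl-2,5-dihydro-1,2-oxamagnesole, ring O–Mg–CH=C–CH2 (not isolated) | CC(C)=CCC/C(C)=C/CC/C(C)=C/CCC1=C[Mg]OC1 | intermediate
11 | (2Z)-3-iodo-2-homofarnesylprop-2-en-1-ol | I/C=C(\CO)CC/C=C(\C)CC/C=C(\C)CCC=C(C)C | intermediate
12 | THP ether of 11 (Z; acetal carbon undefined) | I/C=C(\COC1CCCCO1)CC/C=C(\C)CC/C=C(\C)CCC=C(C)C | intermediate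
13 | ethylene oxide | C1CO1 | starting material
14 | Z-vinyllithium from 12 (not isolated) | [Li]/C=C(\COC1CCCCO1)CC/C=C(\C)CC/C=C(\C)CCC=C(C)C | intermediate
15 | (3Z,7E,11E)-8,12,16-trimethyl-4-[(oxan-2-yloxy)methyl]heptadeca-3,7,11,15-tetraen-1-ol | OCC/C=C(\COC1CCCCO1)CC/C=C(\C)CC/C=C(\C)CCC=C(C)C | intermediate
16 | (3Z,7E,11E)-8,12,16-trimethyl-4-[(oxan-2-yloxy)methyl]heptadeca-3,7,11,15-tetraenal | O=CC/C=C(\COC1CCCCO1)CC/C=C(\C)CC/C=C(\C)CCC=C(C)C | intermediate
17 | methyl propiolate | C#CC(=O)OC | starting material
18 | methyl 2-(diisobutylalumanyl)prop-2-enoate (not isolated) | C=C(C(=O)OC)[Al](CC(C)C)CC(C)C | intermediate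
19 | racemic MBH alcohol, C6–OTHP | C=C(C(=O)OC)C(O)C/C=C(\COC1CCCCO1)CC/C=C(\C)CC/C=C(\C)CCC=C(C)C | intermediate
20 | racemic MBH tert-butyl carbonate, C6–OTHP | C=C(C(=O)OC)C(OC(=O)OC(C)(C)C)C/C=C(\COC1CCCCO1)CC/C=C(\C)CC/C=C(\C)CCC=C(C)C | intermediate
21 | racemic MBH tert-butyl carbonate, free C6–OH (key-step precursor) | C=C(C(=O)OC)C(OC(=O)OC(C)(C)C)C/C=C(\CO)CC/C=C(\C)CC/C=C(\C)CCC=C(C)C | intermediate
22 | allylic ammonium enoate of (DHQ)2PHAL or (DHQD)2PHAL, tert-butoxide salt, drawn as the E enoate (not isolated); the SMILES here and in step 12 omit the stereocentres of the catalyst | COc1ccc2nccc(C(C3CC4CC[N+]3(C/C(C(=O)OC)=C\C/C=C(\CO)CC/C=C(\C)CC/C=C(\C)CCC=C(C)C)CC4CC)Oc3nnc(OC(C4CC5CCN4CC5CC)c4ccnc5ccc(OC)cc45)c4ccccc34)c2c1.CC(C)(C)[O-] | intermediate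
23 | methyl 2-[(2R)-5-homofarnesyl-3,6-dihydro-2H-pyran-2-yl]prop-2-enoate (key-step product) | C=C(C(=O)OC)[C@H]1CC=C(CC/C=C(\C)CC/C=C(\C)CCC=C(C)C)CO1 | intermediate
24 | 2-[(2R)-5-homofarnesyl-3,6-dihydro-2H-pyran-2-yl]prop-2-enoic acid | C=C(C(=O)O)[C@H]1CC=C(CC/C=C(\C)CC/C=C(\C)CCC=C(C)C)CO1 | target

## Step count and risks

Total step count: 13. Longest linear sequence: 13 (from farnesol 1).

**Step 12 (Proposed new method).**
- What may go wrong:
  - The first SN2′ step may be slow on an alkyl-substituted carbonate.
  - The ammonium enoate may lose a doubly allylic C3 proton and eliminate the amine before the ring closes.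
  - tert-Butoxide may compete as a nucleophile.
  - The facial selectivity at C2 may be poor.
- Fallback by known chemistry: set the C2 carbinol centre first and close the ring at the other C–O bond (O1–C6), which leaves C2 untouched.
- It sets out from aldehyde 16. A β-isocupreidine-catalysed asymmetric MBH reaction with 1,1,1,3,3,3-hexafluoroisopropyl acrylate (DMF, −55 °C) should give the (R)-hexafluoroisopropyl ester F1.
- Methanolysis (Et3N, MeOH) gives the (R)-methyl ester F2, and PPTS in MeOH frees the (R)-diol F3.
- MsCl, 2,4,6-collidine and LiCl in DMF at 0 °C convert only the primary allylic hydroxyl into the (R)-allylic chloride F4.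
- NaH in THF at 0 °C closes the ring by an intramolecular Williamson etherification (6-exo-tet) with retention at C2. The fallback comes back to the route at 23.

**Step 5.**
- What may go wrong:
  - Wurtz coupling may occur during Grignard formation.
  - The carbomagnesiation with a long-chain reagent used in small excess may be sluggish.
  - The vinylmagnesium may be protonated by alkyne C–H before iodination.
- Fallback: build the Z alkene by olefination instead of carbometallation.
- It sets out from bromide 6, which alkylates commercial ethyl (diphenoxyphosphoryl)acetate (NaH, DMSO) to the α-homofarnesyl phosphonate F5.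
- A Z-selective Horner–Wadsworth–Emmons reaction of this diaryl phosphonate with commercial 3-(tert-butyldimethylsilyloxy)propanal (NaH, THF, −78 → 0 °C) should give the Z enoate F6.
- DIBAL-H gives the allylic alcohol F7, dihydropyran/PPTS gives the bis-protected diol F8, and TBAF removes the silyl group. The fallback comes back to the route at 15 and so replaces steps 5–7.

**Step 9.**
- What may go wrong:
  - The addition is slow at 0 °C to rt, so the C4=C5 alkene may migrate into conjugation with the aldehyde.
  - Residual hydride may reduce the aldehyde.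
- Fallback: a fast aldol at low temperature followed by elimination.
- It sets out from aldehyde 16. The lithium enolate of methyl 3-(dimethylamino)propanoate (LDA, THF, −78 °C) adds to give the β-hydroxy-α-(dimethylaminomethyl) ester F9.
- MeI in MeOH gives the trimethylammonium iodide F10, and K2CO3 brings about the E1cB-type Hofmann elimination that creates the methylene group. The fallback comes back to the route at 19.

## Further compounds

F1 | step 12 | 1,1,1,3,3,3-hexafluoropropan-2-yl ester of the (R)-MBH alcohol, C6–OTHP | C=C(C(=O)OC(C(F)(F)F)C(F)(F)F)[C@H](O)C/C=C(\COC1CCCCO1)CC/C=C(\C)CC/C=C(\C)CCC=C(C)C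
F2 | step 12 | (R)-methyl ester, the (R) enantiomer of 19 | C=C(C(=O)OC)[C@H](O)C/C=C(\COC1CCCCO1)CC/C=C(\C)CC/C=C(\C)CCC=C(C)C
F3 | step 12 | (R)-diol, free C2–OH and C6–OH | C=C(C(=O)OC)[C@H](O)C/C=C(\CO)CC/C=C(\C)CC/C=C(\C)CCC=C(C)C
F4 | step 12 | (R)-allylic chloride at C6 | C=C(C(=O)OC)[C@H](O)C/C=C(\CCl)CC/C=C(\C)CC/C=C(\C)CCC=C(C)C
F5 | step 5 | ethyl (5E,9E)-2-(diphenoxyphosphoryl)-6,10,14-trimethylpentadeca-5,9,13-trienoate | CCOC(=O)C(CC/C=C(\C)CC/C=C(\C)CCC=C(C)C)P(=O)(Oc1ccccc1)Oc1ccccc1
F6 | step 5 | ethyl (Z)-5-(tert-butyldimethylsilyloxy)-2-homofarnesylpent-2-enoate | CCOC(=O)/C(CC/C=C(\C)CC/C=C(\C)CCC=C(C)C)=C\CCO[Si](C)(C)C(C)(C)C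
F7 | step 5 | (Z)-5-(tert-butyldimethylsilyloxy)-2-homofarnesylpent-2-en-1-ol | OC/C(CC/C=C(\C)CC/C=C(\C)CCC=C(C)C)=C\CCO[Si](C)(C)C(C)(C)C
F8 | step 5 | tert-butyldimethylsilyl ether of 15 | CC(C)(C)[Si](C)(C)OCC/C=C(\COC1CCCCO1)CC/C=C(\C)CC/C=C(\C)CCC=C(C)C
F9 | step 9 | methyl 2-[(dimethylamino)methyl]-3-hydroxy ester from 16 (mixture of diastereomers) | CN(C)CC(C(=O)OC)C(O)C/C=C(\COC1CCCCO1)CC/C=C(\C)CC/C=C(\C)CCC=C(C)C
F10 | step 9 | trimethylammonium iodide of F9 | C[N+](C)(C)CC(C(=O)OC)C(O)C/C=C(\COC1CCCCO1)CC/C=C(\C)CC/C=C(\C)CCC=C(C)C.[I-]
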